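## Structural features

The target is a single cyclopentane in which two neighbouring ring carbons are quaternary; each bears a methyl group, the methyls are cis, and both centres are R. These are the only stereocentres and they stand directly next to each other. One of them carries an acyl carbon that continues as an (E)-enone ending in a tertiary allylic alcohol. The other carries a CH2–C(=O)–CH2–C(CH3)=CH–CH2–aryl arm, so the two ketones are 1,5-related across the two quaternary carbons. The arene is a hydroquinone monomethyl ether whose methoxy group is flanked by a methyl and by the benzylic CH2, with the free hydroxyl para to the methoxy group. Fragile points are the β,γ-unsaturated ketone (its E-alkene is skipped between ketone and arene and can slide into conjugation with either), the enolisable 1,5-diketone/enone pair, the acid-sensitive tertiary allylic alcohol and the oxidation-prone phenol. The real difficulty is the pair of contiguous all-carbon quaternary centres in one absolute sense, one of them bearing a very congested acyl carbon. The key step exploits that each quaternary carbon holds one methyl and that the acyl carbon and the arm sit cis on adjacent ring carbons: bonding the acyl carbon to the second carbon of the arm closes a second five-membered ring, giving 1,5-dimethylbicyclo[3.3.0]octan-2-one, whose two methyls can be laid across the C1=C5 ring-fusion double bond of the corresponding enone.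

## Logic of the disconnections

24 ⇒ 23. The phenolic O–H is exchanged for an O–Si bond. A free electron-rich phenol would not survive strong bases, organometallic reagents or tetravalent lead, whereas a bulky aryl silyl ether does, so all earlier steps can ignore the phenol. The forward step must unmask it without base, because the skipped enone and the 1,5-dicarbonyl array are then already present.

23 ⇒ 22. The acyl carbon and the ketone carbon of the arm are rejoined by a C–C bond, each as a tertiary carbinol, which recloses the second five-membered ring. This turns an open-chain problem into a bicyclic one and keeps both sensitive carbonyl groups hidden in a diol until the penultimate step. The forward cleavage must be specific for the vicinal diol, must work for either relative configuration of the two carbinols, and must spare the alkenes, the arene and the remote tertiary alcohol.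

22 ⇒ 21. The (E)-alkene on the ring carbinol is taken back to an alkyne. A linear alkynyl group reaches a crowded carbonyl far more easily than an alkenyl group, and the two flanking oxygens later direct a trans-selective reduction. The forward step must reduce only the alkyne and give the E geometry.

21 ⇒ 18 + 19. The bond between ring carbon C2 and the alkyne carbon is cut, leaving a ring ketone and a terminal alkyne, so all five carbons of the enone arm come from 19. The forward step is a 1,2-addition to a ketone flanked by two fully substituted carbons; in return that ketone has no α-hydrogen.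

18 ⇒ 16. The C3–O bond is removed. C3 is the only enolisable position of 16, so the oxygen can be placed by enolate oxidation with no question of site. The oxidant must spare the trisubstituted alkene and the arene.

16 ⇒ 5 + 14. The C3–CH2 bond is cut, detaching the whole aryl–alkenyl arm as an allylic bromide and leaving the bare bicyclic ketone. This is the convergent join of the route. It requires clean mono-alkylation at the only enolisable carbon, with direct (SN2) attack on the allylic bromide.

5 ⇒ 3 (through 4). Both C–CH3 bonds at the ring fusion are cut, the β-methyl as a nucleophile and the α-methyl as an electrophile. Both stereocentres disappear in one transform and an achiral, flat enone remains. The forward step must select one face at the β-carbon under catalyst control; the second methyl then has no choice.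

3 ⇒ 1 + 2. The acyl–alkene bond and the ring-closing bond of the cyclopentenone are cut. Two bulk chemicals result. The forward step is a one-pot acylation and electrocyclisation in strong acid.

14 ⇒ 13 ⇒ 10 + 11. The C–Br bond goes back to C–OH, and then the vinyl–methyl and vinyl–benzyl bonds are cut. The alkene geometry is thereby reduced to the syn course of a carbometalation on a three-carbon alkynol. The forward step needs regio- and stereodefined carboalumination and coupling with retention.

10 ⇒ 9 ⇒ 7 ⇒ 6. The C–Br bond goes back to C–OH, then the aryl–CH2 bond next to the methoxy group is cut, then the O–Si bond. The carbon must enter beside the methoxy group and not beside the phenol oxygen, the opposite of what electrophilic substitution of 6 would favour. The forward step therefore relies on metalation directed by the methoxy group while the phenol oxygen is shielded.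

## Other disconnections considered

Alternative 1: The cut leaves both quaternary carbons intact and takes them, already in the right absolute sense, from (1R,3S)-camphoric acid A1; only the C–O bond on one of its geminal methyls is disconnected, so that this methyl becomes the first carbon of the arm. In the forward direction the amide ester A2 (methyl ester on the quaternary carbon, primary carboxamide on the secondary one) would be treated with PhI(OAc)2 and I2 under light. The amidyl radical takes a hydrogen through a six-membered transition state from the only methyl within reach, the one cis to it; iodination, closure through the amide oxygen and hydrolysis would give the cis-fused γ-lactone A3. In its favour, no asymmetric step is needed and the geometry alone selects the right methyl. On certainty of configuration and on precedent this alternative is the better of the two, since the chosen plan rests on an untried catalytic step. Against it, A3 is one carbon short on the arm and carries one carboxyl too many on the ring. The CH2–O carbon is neopentyl between two quaternary centres, so it can only be extended by oxidation and one-carbon homologation; the lactone carbonyl sits on a ring carbon that is CH2 in the target and must be excised by radical decarboxylation; and three carboxyl-level groups must be told apart. Mechanistically, a radical C–H functionalisation of an unactivated methyl is less predictable in efficiency than the ionic steps of the chosen plan. In step economy the alternative would be clearly longer; in cost of the starting material it is equal.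

Alternative 2: The cut removes at once the two bonds from the quaternary carbons to their arms, the quaternary carbon–acyl bond and the quaternary carbon–CH2 bond. In the forward direction 2-tert-butyl-6-methyl-1,3-dioxin-4-one A4 (enantiomer as required for A7) would be irradiated with 1,2-dimethylcyclopentene A5 to give the cis-anti-cis tricyclic photoadduct A6, and acetal hydrolysis with retro-aldol opening of the cyclobutane (de Mayo sequence) would give keto acid A7. In its favour, one step creates both quaternary centres with both arms attached, and the symmetrical alkene removes any head-to-tail question. The cis relationship is enforced by ring fusion exactly as in the chosen plan, so on that point the two are equal. The arms emerge already differentiated as methyl ketone and acid, which is better than the chosen plan, where a ring has to be functionalised and broken to tell them apart. Against it, the absolute configuration depends on face selection by a remote acetal centre in a triplet enone that pyramidalises at its β-carbon, which is hard to foresee; a tetrasubstituted alkene is a sluggish partner; and A4 must first be made enantiopure. The acetyl group of A7 must also be extended by aldol condensation, and its acid arm turned into the skipped enone ketone with a real risk of alkene migration. Both plans stake the absolute configuration on an external chiral element of uncertain efficiency, but the photocycloaddition is an established reaction type, so on precedent the alternative is the better. In step count the two would be similar, the alternative slightly longer once the preparation of A4 is included.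

Alternative 3: The cut removes the vinyl–methyl and vinyl–benzyl bonds of the trisubstituted alkene on an intermediate that already contains the cyclopentane. In the forward direction alkyne A8 (silyl-protected hydroxymethyl group on one quaternary carbon, silyl-protected 2-hydroxypent-4-ynyl arm on the other) would undergo Cp2ZrCl2-catalysed methylalumination and Pd(PPh3)4-catalysed coupling with 10 to give the fully protected product A9. In its favour, the E geometry is fixed reliably and the arene enters late; on convergence this alternative is the better. The bond-forming event is the same one used in step 6 of the chosen route, so on mechanism and precedent the two are equal. Against it, the disconnection leaves the two quaternary centres unsolved, since A8 needs its own asymmetric construction. A9 is also at a low oxidation level, so both arms need deprotection and oxidation, an alkenyl group must still be added to a neopentyl aldehyde, and two alkyl silyl ethers must be handled selectively beside the aryl silyl ether. The chosen plan performs the same alumination and coupling on the three-carbon alkynol 11, where nothing is at risk, and reaches the target three steps after the full skeleton is assembled; the alternative would need about twice as many from A9.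

Key step: step 2

Remarks on the chemistry (assumptions):

- Configuration check: cutting the C2–C3 bond of (1R,5R)-5 turns C1 into the ring carbon bearing the acyl group and C5 into the ring carbon bearing the arm. With the priorities of 24 both are R and the methyls are cis, so (1R,5R)-5 is the enantiomer required.
- The sense of induction of the ligand in step 2 cannot be deduced for this substrate class; the ligand antipode that leads to (1R,5R)-5 is the one meant.
- The centres formed at C3 (steps 8 and 9) and C2 (step 10) of the sacrificial ring are expected as mixtures and both become carbonyl carbons in step 12; they are left unspecified in names and SMILES.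
- Enone 3 carries no auxiliary group: its α-carbon must stay free for the second methyl, so activation has to come from the Lewis acid and the catalyst.

**Step 1**

Reactants: 1 cyclopentene; 2 acrylic acid

Product: 3 bicyclo[3.3.0]oct-1(5)-en-2-one

Conditions: polyphosphoric acid, 60–65 °C

Reagents that add atoms: none

Why: Acylation of 1 by the mixed anhydride of 2 gives 1-cyclopentenyl vinyl ketone, which closes by Nazarov cyclisation (4π conrotatory closure of the pentadienyl cation); loss of a proton places the double bond in the tetrasubstituted ring-fusion position, and no stereocentre is formed.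

**Step 2**

Reactants: 3 bicyclo[3.3.0]oct-1(5)-en-2-one

Product: 5 (1R,5R)-1,5-dimethylbicyclo[3.3.0]octan-2-one, via dimethylaluminium enolate 4 (not isolated)

Conditions: Me3Al (1.5 equiv), Cu(O2CC4H3S) (5 mol %), O,O′-(biphenyl-2,2′-diyl) N,N-bis[1-(naphthalen-2-yl)ethyl]phosphoramidite (10 mol %, non-meso form, enantiomer chosen for (1R,5R)-5), Et2O, −30 °C; then MeLi (1.5 equiv), MeI (5 equiv), THF–DMPU, −30 °C to rt

Reagents that add atoms: trimethylaluminium `C[Al](C)C`; iodomethane `CI`

Why: Proposed new method: Me3Al transmetalates the copper carboxylate to a ligated methylcopper species (monovalent copper), which binds the C1=C5 π-bond of the aluminium-activated enone, adds oxidatively to give a σ-alkyl trivalent copper enolate and eliminates reductively, forming the C5–CH3 bond and enolate 4. The closest known reaction type is the copper–phosphoramidite-catalysed asymmetric conjugate addition of Me3Al to 3-substituted cyclopent-2-enones with enolate trapping, together with the stoichiometric Me2CuLi addition–methylation of 3; new is the catalytic asymmetric version on an enone whose α- and β-carbons are both fully substituted, thought feasible because the ring-fusion alkene is strained and the carbonyl is held by the Lewis-acidic aluminium. No ring is closed; two C–CH3 bonds are formed. The C5 stereocentre is set by the chiral ligand alone, since 3 is achiral and flat and has no bias of its own. MeLi converts 4 into a lithium aluminate enolate nucleophilic enough for SN2 attack on MeI at C1, and the C1 stereocentre is set by the substrate: the methyl must enter on the face of the C5 methyl because a trans-fused bicyclo[3.3.0]octane is prohibitively strained. The step needs 1,4- rather than 1,2-addition (soft copper nucleophile), alkylation at C1 and not at C3 (the enolate is formed regiospecifically and is alkylated cold with excess MeI before proton transfer can move it) and C- rather than O-alkylation (soft electrophile).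

**Step 3**

Reactants: 6 4-methoxy-3-methylphenol

Product: 7 triisopropyl(4-methoxy-3-methylphenoxy)silane

Conditions: iPr3SiCl, imidazole, DMF, rt

Reagents that add atoms: chlorotriisopropylsilane `CC(C)[Si](Cl)(C(C)C)C(C)C`

Why: Silylation of the phenol (substitution at silicon with imidazole as base and nucleophilic catalyst); the bulky silyl group protects the oxygen and later keeps the metalating base away from the positions next to it.

**Step 4**

Reactants: 7 triisopropyl(4-methoxy-3-methylphenoxy)silane

Product: 9 [2-methoxy-3-methyl-5-(triisopropylsilyloxy)phenyl]methanol, via aryllithium 8 (not isolated)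

Conditions: n-BuLi, TMEDA, Et2O, 0 °C to rt; then (CH2O)n, THF, −78 °C to rt

Reagents that add atoms: formaldehyde (from paraformaldehyde) `C=O`

Why: Directed ortho-metalation: the methoxy oxygen guides n-BuLi·TMEDA to its only free ortho position, while the hindered silyloxy group neither binds the base nor lets its ortho positions be reached; the aryllithium is then hydroxymethylated by formaldehyde.

**Step 5**

Reactants: 9 [2-methoxy-3-methyl-5-(triisopropylsilyloxy)phenyl]methanol

Product: 10 [3-(bromomethyl)-4-methoxy-5-methylphenoxy]triisopropylsilane

Conditions: CBr4, PPh3, CH2Cl2, 0 °C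

Reagents that add atoms: carbon tetrabromide `BrC(Br)(Br)Br`

Why: Appel reaction: the alkoxyphosphonium ion is displaced by bromide at the primary benzylic carbon under neutral conditions that leave the aryl silyl ether untouched.

**Step 6**

Reactants: 11 prop-2-yn-1-ol; 10 [3-(bromomethyl)-4-methoxy-5-methylphenoxy]triisopropylsilane

Product: 13 (E)-4-[2-methoxy-3-methyl-5-(triisopropylsilyloxy)phenyl]-2-methylbut-2-en-1-ol, via alkenylalane 12 (not isolated)

Conditions: Me3Al (3 equiv), Cp2ZrCl2 (25 mol %), CH2Cl2, 0 °C to rt; then 10, Pd(PPh3)4 (5 mol %), THF, rt

Reagents that add atoms: trimethylaluminium `C[Al](C)C`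

Why: Zirconium-catalysed carboalumination (Negishi type) of the terminal alkyne, carried as its aluminium alkoxide, adds methyl and aluminium syn with methyl on the internal carbon. Zerovalent palladium then inserts into the C–Br bond of 10, and transmetalation and reductive elimination join alkenyl and benzyl carbons with retention, so the alkene should be E.

**Step 7**

Reactants: 13 (E)-4-[2-methoxy-3-methyl-5-(triisopropylsilyloxy)phenyl]-2-methylbut-2-en-1-ol

Product: 14 {3-[(E)-4-bromo-3-methylbut-2-en-1-yl]-4-methoxy-5-methylphenoxy}triisopropylsilane

Conditions: CBr4, PPh3, CH2Cl2, 0 °C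

Reagents that add atoms: carbon tetrabromide `BrC(Br)(Br)Br`

Why: Appel reaction at a primary allylic alcohol; direct displacement at the CH2 under neutral conditions should keep the alkene position and geometry.

**Step 8**

Reactants: 5 (1R,5R)-1,5-dimethylbicyclo[3.3.0]octan-2-one; 14 {3-[(E)-4-bromo-3-methylbut-2-en-1-yl]-4-methoxy-5-methylphenoxy}triisopropylsilane

Product: 16 (1R,5R)-3-{(E)-4-[2-methoxy-3-methyl-5-(triisopropylsilyloxy)phenyl]-2-methylbut-2-en-1-yl}-1,5-dimethylbicyclo[3.3.0]octan-2-one (C3 epimers), via lithium enolate 15 (not isolated)

Conditions: LiN(iPr)2, THF, −78 °C; then 14, DMPU, −78 to 0 °C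

Reagents that add atoms: none

Why: Ketone enolate alkylation (SN2): 5 can enolise only towards C3 because C1 is quaternary, and the primary allylic bromide is attacked at its CH2. The new C3 centre is of no consequence because it becomes a carbonyl carbon in step 12.

**Step 9**

Reactants: 16 (1R,5R)-3-{(E)-4-[2-methoxy-3-methyl-5-(triisopropylsilyloxy)phenyl]-2-methylbut-2-en-1-yl}-1,5-dimethylbicyclo[3.3.0]octan-2-one

Product: 18 (1R,5R)-3-hydroxy-3-{(E)-4-[2-methoxy-3-methyl-5-(triisopropylsilyloxy)phenyl]-2-methylbut-2-en-1-yl}-1,5-dimethylbicyclo[3.3.0]octan-2-one (C3 epimers), via potassium enolate 17 (not isolated)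

Conditions: KN(SiMe3)2, THF, −78 °C; 3-phenyl-2-(phenylsulfonyl)oxaziridine, −78 °C; aq. NH4Cl

Reagents that add atoms: 3-phenyl-2-(phenylsulfonyl)oxaziridine `O=S(=O)(c1ccccc1)N1OC1c1ccccc1`

Why: Enolate hydroxylation with an N-sulfonyloxaziridine: the only remaining α-hydrogen is at C3, and the potassium enolate attacks the electrophilic oxygen to give the tertiary α-hydroxy ketone; unlike a peracid, the reagent leaves the alkene and the arene alone.

**Step 10**

Reactants: 18 (1R,5R)-3-hydroxy-3-{(E)-4-[2-methoxy-3-methyl-5-(triisopropylsilyloxy)phenyl]-2-methylbut-2-en-1-yl}-1,5-dimethylbicyclo[3.3.0]octan-2-one; 19 2-methylbut-3-yn-2-ol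

Product: 21 (1R,5R)-2-(3-hydroxy-3-methylbut-1-yn-1-yl)-3-{(E)-4-[2-methoxy-3-methyl-5-(triisopropylsilyloxy)phenyl]-2-methylbut-2-en-1-yl}-1,5-dimethylbicyclo[3.3.0]octane-2,3-diol (C2 and C3 epimers), via dilithium alkynide 20 (not isolated)

Conditions: 19 (4 equiv), n-BuLi (8 equiv), THF, −78 to 0 °C; then 18, −78 °C to rt; aq. NH4Cl

Reagents that add atoms: none

Why: 1,2-Addition of a lithium acetylide to a ketone: 18 has no α-hydrogen, so enolisation cannot compete, and the rod-shaped alkynide is the carbon nucleophile best able to reach a carbonyl between two fully substituted carbons; one equivalent is consumed by the hydroxyl. The C2 configuration is immaterial.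

**Step 11**

Reactants: 21 (1R,5R)-2-(3-hydroxy-3-methylbut-1-yn-1-yl)-3-{(E)-4-[2-methoxy-3-methyl-5-(triisopropylsilyloxy)phenyl]-2-methylbut-2-en-1-yl}-1,5-dimethylbicyclo[3.3.0]octane-2,3-diol

Product: 22 (1R,5R)-2-[(E)-3-hydroxy-3-methylbut-1-en-1-yl]-3-{(E)-4-[2-methoxy-3-methyl-5-(triisopropylsilyloxy)phenyl]-2-methylbut-2-en-1-yl}-1,5-dimethylbicyclo[3.3.0]octane-2,3-diol

Conditions: NaAlH2(OCH2CH2OMe)2, THF, 0 °C to rt; aq. potassium sodium tartrate

Reagents that add atoms: none

Why: trans-Hydroalumination of a propargylic alkoxide: aluminium bound to a flanking alkoxide delivers hydride intramolecularly, and protonolysis of the alkenylaluminate gives the (E)-alkene; the isolated alkene and the aryl silyl ether should be inert to the hydride at this temperature.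

**Step 12**

Reactants: 22 (1R,5R)-2-[(E)-3-hydroxy-3-methylbut-1-en-1-yl]-3-{(E)-4-[2-methoxy-3-methyl-5-(triisopropylsilyloxy)phenyl]-2-methylbut-2-en-1-yl}-1,5-dimethylbicyclo[3.3.0]octane-2,3-diol

Product: 23 (E)-4-hydroxy-1-[(1R,2R)-2-{(E)-6-[2-methoxy-3-methyl-5-(triisopropylsilyloxy)phenyl]-4-methyl-2-oxohex-4-en-1-yl}-1,2-dimethylcyclopentyl]-4-methylpent-2-en-1-one

Conditions: Pb(OAc)4, pyridine, CH2Cl2, −20 °C to rt

Reagents that add atoms: none

Why: Criegee glycol cleavage: tetravalent lead forms a diester with the ditertiary diol and breaks the C2–C3 bond, leaving divalent lead; C2 becomes the enone carbonyl and C3 the ketone of the arm, so both fragile carbonyl groups appear only here. Diols on five-membered rings are cleaved in either relative configuration (pyridine assists the slower trans case), and the 1,4-related tertiary alcohol is not a glycol. The two quaternary stereocentres are untouched.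

**Step 13**

Reactants: 23 (E)-4-hydroxy-1-[(1R,2R)-2-{(E)-6-[2-methoxy-3-methyl-5-(triisopropylsilyloxy)phenyl]-4-methyl-2-oxohex-4-en-1-yl}-1,2-dimethylcyclopentyl]-4-methylpent-2-en-1-one

Product: 24 (E)-4-hydroxy-1-[(1R,2R)-2-[(E)-6-(5-hydroxy-2-methoxy-3-methylphenyl)-4-methyl-2-oxohex-4-en-1-yl]-1,2-dimethylcyclopentyl]-4-methylpent-2-en-1-one

Conditions: Bu4NF, AcOH (1:1), THF, 0 °C

Reagents that add atoms: none

Why: Fluoride-induced cleavage of the aryl silyl ether (attack at silicon, phenoxide as leaving group); acetic acid buffers the medium so that the β,γ-unsaturated ketone should not isomerise and the 1,5-dicarbonyl array should not close by aldol or Michael reaction.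

Compound list

```
1 | cyclopentene | C1=CCCC1 | starting material
2 | acrylic acid | C=CC(=O)O | starting material
3 | bicyclo[3.3.0]oct-1(5)-en-2-one | O=C1CCC2=C1CCC2 | intermediate
4 | dimethylaluminium (5R)-5-methylbicyclo[3.3.0]oct-1-en-2-olate (not isolated) | C[Al](C)OC1=C2CCC[C@]2(C)CC1 | intermediate
5 | (1R,5R)-1,5-dimethylbicyclo[3.3.0]octan-2-one (cis) | O=C1CC[C@@]2(C)CCC[C@@]12C | intermediate
6 | 4-methoxy-3-methylphenol | COc1ccc(O)cc1C | starting material
7 | triisopropyl(4-methoxy-3-methylphenoxy)silane | COc1ccc(O[Si](C(C)C)(C(C)C)C(C)C)cc1C | intermediate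
8 | [2-methoxy-3-methyl-5-(triisopropylsilyloxy)phenyl]lithium (not isolated) | COc1c(C)cc(O[Si](C(C)C)(C(C)C)C(C)C)cc1[Li] | intermediate
9 | [2-methoxy-3-methyl-5-(triisopropylsilyloxy)phenyl]methanol | COc1c(C)cc(O[Si](C(C)C)(C(C)C)C(C)C)cc1CO | intermediate
10 | [3-(bromomethyl)-4-methoxy-5-methylphenoxy]triisopropylsilane | COc1c(C)cc(O[Si](C(C)C)(C(C)C)C(C)C)cc1CBr | intermediate
11 | prop-2-yn-1-ol | C#CCO | starting material
12 | dimethyl[(E)-3-(dimethylalumanyloxy)-2-methylprop-1-en-1-yl]alumane (not isolated) | C[Al](C)/C=C(\C)CO[Al](C)C | intermediate
13 | (E)-4-[2-methoxy-3-methyl-5-(triisopropylsilyloxy)phenyl]-2-methylbut-2-en-1-ol | COc1c(C)cc(O[Si](C(C)C)(C(C)C)C(C)C)cc1C/C=C(\C)CO | intermediate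
14 | {3-[(E)-4-bromo-3-methylbut-2-en-1-yl]-4-methoxy-5-methylphenoxy}triisopropylsilane | COc1c(C)cc(O[Si](C(C)C)(C(C)C)C(C)C)cc1C/C=C(\C)CBr | intermediate
15 | lithium (1R,5R)-1,5-dimethylbicyclo[3.3.0]oct-2-en-2-olate (not isolated) | [Li]OC1=CC[C@@]2(C)CCC[C@@]12C | intermediate
16 | (1R,5R)-3-{(E)-4-[2-methoxy-3-methyl-5-(triisopropylsilyloxy)phenyl]-2-methylbut-2-en-1-yl}-1,5-dimethylbicyclo[3.3.0]octan-2-one (C3 epimers) | O=C1C(C/C(C)=C/Cc2cc(O[Si](C(C)C)(C(C)C)C(C)C)cc(C)c2OC)C[C@@]2(C)CCC[C@@]12C | intermediate
17 | potassium (1R,5R)-3-{(E)-4-[2-methoxy-3-methyl-5-(triisopropylsilyloxy)phenyl]-2-methylbut-2-en-1-yl}-1,5-dimethylbicyclo[3.3.0]oct-2-en-2-olate (not isolated) | [K]OC1=C(C/C(C)=C/Cc2cc(O[Si](C(C)C)(C(C)C)C(C)C)cc(C)c2OC)C[C@@]2(C)CCC[C@@]12C | intermediate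
18 | (1R,5R)-3-hydroxy-3-{(E)-4-[2-methoxy-3-methyl-5-(triisopropylsilyloxy)phenyl]-2-methylbut-2-en-1-yl}-1,5-dimethylbicyclo[3.3.0]octan-2-one (C3 epimers) | O=C1C(O)(C/C(C)=C/Cc2cc(O[Si](C(C)C)(C(C)C)C(C)C)cc(C)c2OC)C[C@@]2(C)CCC[C@@]12C | intermediate
19 | 2-methylbut-3-yn-2-ol | CC(C)(O)C#C | starting material
20 | lithium 4-lithio-2-methylbut-3-yn-2-olate (not isolated) | [Li]C#CC(C)(C)O[Li] | intermediate
21 | (1R,5R)-2-(3-hydroxy-3-methylbut-1-yn-1-yl)-3-{(E)-4-[2-methoxy-3-methyl-5-(triisopropylsilyloxy)phenyl]-2-methylbut-2-en-1-yl}-1,5-dimethylbicyclo[3.3.0]octane-2,3-diol (C2, C3 epimers) | OC1(C#CC(C)(C)O)C(O)(C/C(C)=C/Cc2cc(O[Si](C(C)C)(C(C)C)C(C)C)cc(C)c2OC)C[C@@]2(C)CCC[C@@]12C | intermediate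
22 | (1R,5R)-2-[(E)-3-hydroxy-3-methylbut-1-en-1-yl]-3-{(E)-4-[2-methoxy-3-methyl-5-(triisopropylsilyloxy)phenyl]-2-methylbut-2-en-1-yl}-1,5-dimethylbicyclo[3.3.0]octane-2,3-diol (C2, C3 epimers) | OC1(/C=C/C(C)(C)O)C(O)(C/C(C)=C/Cc2cc(O[Si](C(C)C)(C(C)C)C(C)C)cc(C)c2OC)C[C@@]2(C)CCC[C@@]12C | intermediate
23 | (E)-4-hydroxy-1-[(1R,2R)-2-{(E)-6-[2-methoxy-3-methyl-5-(triisopropylsilyloxy)phenyl]-4-methyl-2-oxohex-4-en-1-yl}-1,2-dimethylcyclopentyl]-4-methylpent-2-en-1-one | COc1c(C)cc(O[Si](C(C)C)(C(C)C)C(C)C)cc1C/C=C(\C)CC(=O)C[C@@]1(C)CCC[C@@]1(C)C(=O)/C=C/C(C)(C)O | intermediate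
24 | (E)-4-hydroxy-1-[(1R,2R)-2-[(E)-6-(5-hydroxy-2-methoxy-3-methylphenyl)-4-methyl-2-oxohex-4-en-1-yl]-1,2-dimethylcyclopentyl]-4-methylpent-2-en-1-one | COc1c(C)cc(O)cc1C/C=C(\C)CC(=O)C[C@@]1(C)CCC[C@@]1(C)C(=O)/C=C/C(C)(C)O | target
```

Total step count: 13. Longest linear sequence: 11 steps (6 to 24, steps 3–13); the branch from 1 runs through 8 steps (steps 1, 2 and 8–13).

Least certain steps

Step 2 (key step, proposed new method). The most likely failure is lack of turnover or poor enantioface selection, because the β-carbon is fully substituted and the catalyst must distinguish the faces of a flat substrate with no polar handle. Direct 1,2-addition of Me3Al and migration of the enolate to C3 before methylation are the competing processes. The fallback uses known chemistry and sets out from 3. Stoichiometric Me2CuLi in Et2O, followed by MeI with DMPU, should give racemic cis-1,5-dimethylbicyclo[3.3.0]octan-2-one F1. Lithiated (S)-N,S-dimethyl-S-phenylsulfoximine is then added to F1 and the diastereomeric adducts are separated by chromatography. The adduct of the (1R,5R) ketone, β-hydroxysulfoximine F2, is heated in toluene; this releases the sulfoximine and returns to the route at 5. The price is half of the material and three operations in place of one.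

Step 10. The most likely failure is no addition at all, because the carbonyl lies between two fully substituted carbons and next to an alkoxide; on prolonged warming a base-induced α-ketol rearrangement could also set in. The fallback leaves the route at 18 and rejoins it at 23, forming the acyl–alkenyl bond only after the ring is opened. LiAlH4 reduces 18 to (1R,5R)-3-{(E)-4-[2-methoxy-3-methyl-5-(triisopropylsilyloxy)phenyl]-2-methylbut-2-en-1-yl}-1,5-dimethylbicyclo[3.3.0]octane-2,3-diol F3, and Pb(OAc)4 cleaves it to keto aldehyde F4. (E)-4-Iodo-2-methylbut-3-en-2-ol F5, made from 19 with Cp2Zr(H)Cl and then I2, is coupled to the aldehyde with CrCl2 and catalytic NiCl2 (Nozaki–Hiyama–Kishi reaction; divalent chromium is neither basic nor reactive towards the ketone) to give allylic alcohol F6. Dess–Martin periodinane then oxidises F6 to 23.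

Step 12. The most likely failure is slow formation of the cyclic lead diester if the two hydroxyls are trans, which would give the oxidant time to attack the electron-rich arene or the allylic positions. The fallback leaves the route at 18 and rejoins it at 23, using a cleavage that does not depend on diol geometry. Periodic acid (H5IO6, aqueous THF) cleaves the α-hydroxy ketone through its hydrate to keto acid F7. NaBH4 reduces the ketone, and acidification (or a carbodiimide if needed) closes δ-lactone F8. (E)-2-Methyl-4-(tributylstannyl)but-3-en-2-ol F9, from 19 and Bu3SnH with a radical initiator, is converted with n-BuLi into the dilithio alkenyl alkoxide. This is added once to the lactone carbonyl at −78 °C to give hydroxy enone F10 (in equilibrium with its cyclic hemiketal). Dess–Martin periodinane then gives 23.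

Step 4. The most likely failure is metalation at the wrong site: next to the silyloxy group, at the benzylic methyl, or with migration of silicon from oxygen to carbon. The fallback leaves the route at 7 and rejoins it at 9, replacing deprotonation by sterically governed C–H borylation. [Ir(OMe)(cod)]2 with 4,4′-di-tert-butyl-2,2′-bipyridine and B2pin2 should borylate the least hindered C–H, the one next to the small methoxy group, giving aryl boronate F11. Matteson homologation with LiCH2Cl (from BrCH2Cl and n-BuLi) inserts the CH2 to give benzyl boronate F12, and oxidation with NaBO3 gives 9.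

Further compounds

```
F1 | step 2 | cis-1,5-dimethylbicyclo[3.3.0]octan-2-one (racemate, drawn without configuration) | O=C1CCC2(C)CCCC12C
F2 | step 2 | (1R,5R)-1,5-dimethyl-2-{[(S)-N-methyl-S-phenylsulfonimidoyl]methyl}bicyclo[3.3.0]octan-2-ol (carbinol configuration as formed) | CN=[S@@](CC1(O)CC[C@@]2(C)CCC[C@@]12C)(=O)c1ccccc1
F3 | step 10 | (1R,5R)-3-{(E)-4-[2-methoxy-3-methyl-5-(triisopropylsilyloxy)phenyl]-2-methylbut-2-en-1-yl}-1,5-dimethylbicyclo[3.3.0]octane-2,3-diol (C2, C3 epimers) | OC1C(O)(C/C(C)=C/Cc2cc(O[Si](C(C)C)(C(C)C)C(C)C)cc(C)c2OC)C[C@@]2(C)CCC[C@@]12C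
F4 | step 10 | (1R,2R)-2-{(E)-6-[2-methoxy-3-methyl-5-(triisopropylsilyloxy)phenyl]-4-methyl-2-oxohex-4-en-1-yl}-1,2-dimethylcyclopentane-1-carbaldehyde | COc1c(C)cc(O[Si](C(C)C)(C(C)C)C(C)C)cc1C/C=C(\C)CC(=O)C[C@@]1(C)CCC[C@@]1(C)C=O
F5 | step 10 | (E)-4-iodo-2-methylbut-3-en-2-ol | CC(C)(O)/C=C/I
F6 | step 10 | (E)-1-[(1R,2R)-2-{(E)-6-[2-methoxy-3-methyl-5-(triisopropylsilyloxy)phenyl]-4-methyl-2-oxohex-4-en-1-yl}-1,2-dimethylcyclopentyl]-4-methylpent-2-ene-1,4-diol (C1 epimers) | COc1c(C)cc(O[Si](C(C)C)(C(C)C)C(C)C)cc1C/C=C(\C)CC(=O)C[C@@]1(C)CCC[C@@]1(C)C(O)/C=C/C(C)(C)O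
F7 | step 12 | (1R,2R)-2-{(E)-6-[2-methoxy-3-methyl-5-(triisopropylsilyloxy)phenyl]-4-methyl-2-oxohex-4-en-1-yl}-1,2-dimethylcyclopentane-1-carboxylic acid | COc1c(C)cc(O[Si](C(C)C)(C(C)C)C(C)C)cc1C/C=C(\C)CC(=O)C[C@@]1(C)CCC[C@@]1(C)C(=O)O
F8 | step 12 | (4aR,7aR)-3-{(E)-4-[2-methoxy-3-methyl-5-(triisopropylsilyloxy)phenyl]-2-methylbut-2-en-1-yl}-4a,7a-dimethylhexahydrocyclopenta[c]pyran-1(3H)-one (C3 epimers) | COc1c(C)cc(O[Si](C(C)C)(C(C)C)C(C)C)cc1C/C=C(\C)CC1C[C@@]2(C)CCC[C@@]2(C)C(=O)O1
F9 | step 12 | (E)-2-methyl-4-(tributylstannyl)but-3-en-2-ol | CC(C)(O)/C=C/[Sn](CCCC)(CCCC)CCCC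
F10 | step 12 | (E)-4-hydroxy-1-[(1R,2R)-2-{(E)-2-hydroxy-6-[2-methoxy-3-methyl-5-(triisopropylsilyloxy)phenyl]-4-methylhex-4-en-1-yl}-1,2-dimethylcyclopentyl]-4-methylpent-2-en-1-one (carbinol epimers) | COc1c(C)cc(O[Si](C(C)C)(C(C)C)C(C)C)cc1C/C=C(\C)CC(O)C[C@@]1(C)CCC[C@@]1(C)C(=O)/C=C/C(C)(C)O
F11 | step 4 | 2-[2-methoxy-3-methyl-5-(triisopropylsilyloxy)phenyl]-4,4,5,5-tetramethyl-1,3,2-dioxaborolane | COc1c(C)cc(O[Si](C(C)C)(C(C)C)C(C)C)cc1B1OC(C)(C)C(C)(C)O1
F12 | step 4 | 2-[2-methoxy-3-methyl-5-(triisopropylsilyloxy)benzyl]-4,4,5,5-tetramethyl-1,3,2-dioxaborolane | COc1c(C)cc(O[Si](C(C)C)(C(C)C)C(C)C)cc1CB1OC(C)(C)C(C)(C)O1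
A1 | alternative 1 | (1R,3S)-camphoric acid | OC(=O)[C@]1(C)CC[C@H](C(=O)O)C1(C)C
A2 | alternative 1 | methyl (1R,3S)-3-carbamoyl-1,2,2-trimethylcyclopentane-1-carboxylate | COC(=O)[C@]1(C)CC[C@H](C(N)=O)C1(C)C
A3 | alternative 1 | methyl (1S,5S,8R)-1,8-dimethyl-4-oxo-3-oxabicyclo[3.3.0]octane-8-carboxylate | COC(=O)[C@]1(C)CC[C@@H]2C(=O)OC[C@]12C
A4 | alternative 2 | 2-tert-butyl-6-methyl-1,3-dioxin-4-one (one enantiomer; the structures of A4 and A6 do not show the hand of the acetal centre) | CC1=CC(=O)OC(C(C)(C)C)O1
A5 | alternative 2 | 1,2-dimethylcyclopentene | CC1=C(C)CCC1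
A6 | alternative 2 | cis-anti-cis tricyclic photoadduct (cyclobutane fused to dioxanone and cyclopentane) | C[C@@]12OC(C(C)(C)C)OC(=O)[C@@H]1[C@@]1(C)CCC[C@@]21C
A7 | alternative 2 | 2-[(1R,2R)-2-acetyl-1,2-dimethylcyclopentyl]acetic acid | CC(=O)[C@]1(C)CCC[C@]1(C)CC(=O)O
A8 | alternative 3 | tert-butyl{[(1R,2R)-2-[(S)-2-(tert-butyldimethylsilyloxy)pent-4-yn-1-yl]-1,2-dimethylcyclopentyl]methoxy}dimethylsilane | C#CC[C@H](O[Si](C)(C)C(C)(C)C)C[C@@]1(C)CCC[C@@]1(C)CO[Si](C)(C)C(C)(C)C
A9 | alternative 3 | fully protected (E)-alkene coupling product | COc1c(C)cc(O[Si](C(C)C)(C(C)C)C(C)C)cc1C/C=C(\C)C[C@H](O[Si](C)(C)C(C)(C)C)C[C@@]1(C)CCC[C@@]1(C)CO[Si](C)(C)C(C)(C)C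
```
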